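(All runs were generated by integration for substances that don't exist; noise was put on by code.)

Hold the eta run against the delta run at the last reading: target is 66.8% of the charge in delta and 66.7% in eta. So the share made follows time rather than charge, and the epsilon run, charged like delta, should follow delta's curve.

| flask | starting material | time |
|---|---|---|
| delta | 0.800 M |  |
| eta | 2.40 M |  |
| epsilon | 0.800 M | 22 min |

| delta run: time / min | delta run: [target] / M | eta run: time / min | eta run: [target] / M |
|---|---|---|---|
| 0.56 | 0.0512 | 0.56 | 0.1489 |
| 1.7 | 0.2023 | 1.7 | 0.6059 |
| 3.2 | 0.3600 | 3.2 | 1.0813 |
| 5.1 | 0.4763 | 5.1 | 1.4327 |
| 7.3 | 0.5343 | 7.3 | 1.6015 |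

(standard deviation of a reading: 0.002 M)

1. the power of [starting material] that the first rate follows, about the charge of the delta run; measure it at two percent of starting material made into target (one fixed amount of target, the same in the runs compared)
2. target in the epsilon run at 22 min, as a share of the starting material charged

- Overall: starting material -> target.
- Constant volume, constant temperature.
- An order is taken over about fifteen percent of the charge, up and down.

Now follow one molecule through the delta run. Between 1.7 min and 3.2 min, divide the slope of c(target) by the charge less c(target), which gives 0.203 min⁻¹. Call this the feed chance: the first-order chance per minute that an unmade molecule becomes target. But between 5.1 min and 7.3 min that chance asks for a slope of 0.0597 M min⁻¹, and the delta run shows 0.0264 M min⁻¹, which is less. Read the gap as target leaving again, at 0.0660 min⁻¹. Running both chances on from the last reading, my own reckoning for the epsilon run is 41.5%.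

The forecast gives 0.6 for the order, which I have not reckoned, and 71% for the share, where it differs from my reckoning: “The remainder is lost to equilibrium or a side path.”

The flask gives 0.66 and 46.1%.

    starting material ⇌ intermediate (0.2100 min⁻¹, 0.02358 min⁻¹)
    intermediate → target (1.938 min⁻¹)
    target → decomposed product (0.04476 min⁻¹)
    starting material → target (0.03468 min⁻¹)

Take the conversion of target into decomposed product out of the epsilon run, and target at 22 min stands at 99.5% instead of 46.1%, which is 99% of what is missing. For that stripped run, the feed chance of 0.203 min⁻¹ gives 98.9% of the charge made by 22 min. By the same estimate about that share has been made in the epsilon run too, yet the epsilon run holds 46.1%.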